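**Retrosynthetic overview**
1. Numbering follows bicyclo[4.3.1]decane. C1 and C6 are the bridgeheads. C2–C5 is the four-carbon bridge (side chain on C2, OAc on C3, =CH2 on C5). C7–C9 is the three-carbon bridge (CHO on C9). C10 is the acetoxy-bearing one-carbon bridge.
2. Enabling feature: in the nine-membered perimeter ring C1–C9, the two trigonal carbons C9 and C5 are 1,6-related through C1–C2–C3–C4. Read as ketones, they are the retron of an oxy-Cope rearrangement whose new σ bond is C2–C3. C10 is β to C9, which is the retron of an acylation of the C9 enolate at C1.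
3. Disconnections: the CHO comes from a C9 enol triflate and CO, the =CH2 from a C5 ketone, and C10–OAc from a bridge ketone. The bicyclic 9,10-dione comes from a cis-1,2-dialkenylcyclopentanolate that carries a temporary C5–C9 bond and a C6 ester (the future C10).
4. Ring order: the cyclopentane C5–C6–C7–C8–C9 is bought in. A [3,3] ring expansion turns it into the nine-membered ring and cleaves the temporary bond. The six- and seven-membered rings then form together by transannular C1–C10 closure.
5. Building blocks: methyl 3-oxocyclopent-1-ene-1-carboxylate and (S)-β-citronellene, which supplies the side-chain stereocentre.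

Key step: step 8

Remark: compounds 1 and 8 are taken as commercially available. The BINAP antipode in step 1 is the one that delivers the 1R series.

Step 1
Reactants: 1 methyl 3-oxocyclopent-1-ene-1-carboxylate
Product: 3 methyl (1R,2S)-3-oxo-2-(prop-2-en-1-yl)cyclopentane-1-carboxylate (trans), via diphenylsilyl enol ether 2 (not isolated)
Conditions: CuCl, NaOt-Bu, (R)-p-tol-BINAP (cat.), Ph2SiH2, toluene, 0 °C; then allyl bromide, Bu4N[Ph3SiF2], CH2Cl2, rt
Reagents that add atoms: allyl bromide C=CCBr
Why: Asymmetric copper hydride conjugate reduction delivers hydride under ligand control to the enone β-carbon (setting the future C6) and gives the regiodefined silyl enol ether 2, whose fluoride-triggered allylation occurs anti to the ester (conjugate reduction–alkylation).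

Step 2
Reactants: 3 methyl (1R,2S)-3-oxo-2-(prop-2-en-1-yl)cyclopentane-1-carboxylate
Product: 4 methyl (1R)-3-(tert-butyldimethylsilyloxy)-2-(prop-2-en-1-yl)cyclopent-2-ene-1-carboxylate
Conditions: TBSOTf, Et3N, CH2Cl2, 0 °C to rt
Reagents that add atoms: TBSOTf CC(C)(C)[Si](C)(C)OS(=O)(=O)C(F)(F)F
Why: Soft enolisation under equilibrating conditions should give the tetrasubstituted silyl enol ether because the C2–H is the more acidic α-hydrogen, and the C2 centre is erased on purpose (silyl enol ether formation).

Step 3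
Reactants: 4 methyl (1R)-3-(tert-butyldimethylsilyloxy)-2-(prop-2-en-1-yl)cyclopent-2-ene-1-carboxylate
Product: 5 methyl (1R,2S)-2-(tert-butyldimethylsilyloxy)-3-oxo-2-(prop-2-en-1-yl)cyclopentane-1-carboxylate (allyl cis to the ester)
Conditions: m-CPBA, NaHCO3, CH2Cl2, −20 °C to rt
Reagents that add atoms: m-CPBA O=C(OO)c1cccc(Cl)c1
Why: In this Rubottom oxidation the electron-rich enol ether is epoxidised before the terminal alkene and from the face anti to the neighbouring ester, and the silyloxy epoxide collapses with an O-to-O silyl shift, which sets the quaternary carbinol centre with oxygen trans and allyl cis to the ester.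

Step 4
Reactants: 5 methyl (1R,2S)-2-(tert-butyldimethylsilyloxy)-3-oxo-2-(prop-2-en-1-yl)cyclopentane-1-carboxylate
Product: 6 methyl (1R,2S)-2-(tert-butyldimethylsilyloxy)-3-oxo-2-(2-oxoethyl)cyclopentane-1-carboxylate
Conditions: O3, CH2Cl2–MeOH, −78 °C; Me2S
Reagents that add atoms: ozone [O-][O+]=O
Why: Ozonolysis with reductive work-up cleaves the only C=C bond to the aldehyde and touches no stereocentre.

Step 5
Reactants: 6 methyl (1R,2S)-2-(tert-butyldimethylsilyloxy)-3-oxo-2-(2-oxoethyl)cyclopentane-1-carboxylate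
Product: 7 methyl (1R,2S)-2-(tert-butyldimethylsilyloxy)-2-[(E)-2-(tert-butyldimethylsilyloxy)ethenyl]-3-oxocyclopentane-1-carboxylate
Conditions: TBSOTf (1.05 equiv), Et3N, CH2Cl2, −78 to 0 °C
Reagents that add atoms: TBSOTf CC(C)(C)[Si](C)(C)OS(=O)(=O)C(F)(F)F
Why: Soft enolisation should silylate the more reactive aldehyde before the hindered ketone, and allylic strain against the adjacent quaternary carbon should favour the E silyl enol ether (silyl enol ether formation).

Step 6
Reactants: 8 (3S)-3,7-dimethylocta-1,6-diene ((S)-β-citronellene)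
Product: 9 2-[(1E,3S)-3,7-dimethylocta-1,6-dien-1-yl]-4,4,5,5-tetramethyl-1,3,2-dioxaborolane
Conditions: vinylboronic acid pinacol ester, second-generation Grubbs catalyst (cat.), CH2Cl2, 40 °C
Reagents that add atoms: vinylboronic acid pinacol ester C=CB1OC(C)(C)C(C)(C)O1
Why: Olefin cross-metathesis of the monosubstituted alkene with a vinylboronate is E-selective and leaves the trisubstituted alkene and the allylic stereocentre untouched.

Step 7
Reactants: 9 2-[(1E,3S)-3,7-dimethylocta-1,6-dien-1-yl]-4,4,5,5-tetramethyl-1,3,2-dioxaborolane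
Product: 10 (1E,3S)-1-iodo-3,7-dimethylocta-1,6-diene
Conditions: NaOH, I2, THF–H2O, 0 °C
Reagents that add atoms: iodine II
Why: Base-mediated iododeboronation of an alkenylboronate proceeds with retention of the E geometry.

Step 8
Reactants: 10 (1E,3S)-1-iodo-3,7-dimethylocta-1,6-diene; 7 methyl (1R,2S)-2-(tert-butyldimethylsilyloxy)-2-[(E)-2-(tert-butyldimethylsilyloxy)ethenyl]-3-oxocyclopentane-1-carboxylate
Product: 15 3,5-bis(tert-butyldimethylsilyloxy)-2-[(2S)-6-methylhept-5-en-2-yl]bicyclo[4.3.1]dec-4-ene-9,10-dione (C1 C2 C3 C6 arranged in space as in 21), via alkenyllithium 11 (not isolated), via alkenylmagnesium bromide 12 (not isolated), via magnesium carbinolate 13 (not isolated), via cyclononadienolate 14 (not isolated)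
Conditions: 10, t-BuLi (2 equiv), Et2O, −78 °C; MgBr2·OEt2; then 7, toluene–THF, −78 °C to rt; aq NH4Cl
Reagents that add atoms: none
Why: The alkenyl Grignard reagent adds to the ring ketone of 7 (faster than to the ester) anti to the bulky, electronegative α-OTBS group, where Felkin–Anh and steric control agree, so the two E-alkenyl groups stand cis on the cyclopentane in 13. The alkoxide then triggers an anion-accelerated oxy-Cope rearrangement through the boat-like array open to a cis-1,2-dialkenylcyclopentane, which forms C2–C3, cleaves the temporary C5–C9 bond and expands the five-membered ring to the Z,Z-cyclononadiene 14. Because both alkene termini are E and react suprafacially, the side chain on C2 and the silyloxy group on C3 should come out cis to each other, and their relation to C6 follows from the all-cis placement of the ester and the two alkenyl groups set in steps 1 and 3 and in the addition. The regiodefined magnesium enolate (O on C9, nucleophilic C1) lies across the ring from the C6 ester and closes C1–C10 by a transannular Dieckmann acylation (6-exo-trig at the ester carbonyl), which creates the six- and seven-membered rings at once and can form C1 only with the bridge cis to C6. The second oxygenated terminus stays masked as the neutral silyl enol ether at C5, so only one enolate exists and C5 and C9 remain differentiated for the endgame. Carbonyl addition followed by anionic oxy-Cope ring expansion of a 2-alkenylcyclopentanone and transannular Dieckmann closure to a bicyclo[4.3.1]decane is a known cascade type.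

Step 9
Reactants: 15 3,5-bis(tert-butyldimethylsilyloxy)-2-[(2S)-6-methylhept-5-en-2-yl]bicyclo[4.3.1]dec-4-ene-9,10-dione
Product: 16 3,5-bis(tert-butyldimethylsilyloxy)-2-[(2S)-6-methylhept-5-en-2-yl]-10-oxobicyclo[4.3.1]deca-4,8-dien-9-yl trifluoromethanesulfonate
Conditions: KHMDS, THF, −78 °C; PhNTf2
Reagents that add atoms: N-phenylbis(trifluoromethanesulfonimide) O=S(=O)(N(c1ccccc1)S(=O)(=O)C(F)(F)F)C(F)(F)F
Why: Kinetic deprotonation should occur only at C8, because every other α-position is a bridgehead whose C–H bond is poorly aligned with the carbonyl π systems, and the enolate is trapped as the enol triflate (enol triflate formation).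

Step 10
Reactants: 16 the C9 enol triflate with the C10 ketone
Product: 17 3,5-bis(tert-butyldimethylsilyloxy)-10-hydroxy-2-[(2S)-6-methylhept-5-en-2-yl]bicyclo[4.3.1]deca-4,8-dien-9-yl trifluoromethanesulfonate (OH syn to the four-carbon bridge)
Conditions: NaBH4, MeOH–CH2Cl2, −20 °C
Reagents that add atoms: none
Why: Hydride should reach the bridge ketone from the open face above the flat C8=C9 bridge rather than from the face shielded by the substituted four-carbon bridge, which sets C10 with OH syn to the four-carbon bridge (diastereoselective borohydride reduction).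

Step 11
Reactants: 17 the C10 alcohol
Product: 18 3,10-dihydroxy-2-[(2S)-6-methylhept-5-en-2-yl]-5-oxobicyclo[4.3.1]dec-8-en-9-yl trifluoromethanesulfonate
Conditions: HF·pyridine, THF, 0 °C
Reagents that add atoms: none
Why: Fluoride-induced desilylation cleaves the secondary silyl ether and converts the silyl enol ether into the C5 ketone under non-basic conditions that avoid β-elimination and retro-aldol cleavage.

Step 12
Reactants: 18 the 3,10-dihydroxy C5 ketone
Product: 19 3,10-dihydroxy-5-methylidene-2-[(2S)-6-methylhept-5-en-2-yl]bicyclo[4.3.1]dec-8-en-9-yl trifluoromethanesulfonate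
Conditions: Zn, CH2Br2, TiCl4, THF–CH2Cl2, 0 °C to rt
Reagents that add atoms: dibromomethane BrCBr
Why: The non-basic gem-dimetallic reagent of the Takai–Lombardo methylenation olefinates hindered, base-sensitive β-hydroxy ketones without enolisation and tolerates free hydroxy groups and the enol triflate.

Step 13
Reactants: 19 the 5-methylidene diol
Product: 20 3,10-diacetoxy-5-methylidene-2-[(2S)-6-methylhept-5-en-2-yl]bicyclo[4.3.1]dec-8-en-9-yl trifluoromethanesulfonate
Conditions: Ac2O, pyridine, DMAP (cat.), CH2Cl2, 0 °C to rt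
Reagents that add atoms: acetic anhydride CC(=O)OC(C)=O
Why: DMAP-catalysed acylation esterifies both secondary alcohols with retention, and no ketone that could trigger β-elimination remains.

Step 14
Reactants: 20 the diacetoxy enol triflate
Product: 21 (1R,2R,3S,6R,10S)-3,10-diacetoxy-5-methylidene-2-[(2S)-6-methylhept-5-en-2-yl]bicyclo[4.3.1]dec-8-ene-9-carbaldehyde (target)
Conditions: Pd(PPh3)4 (cat.), CO (1 atm), Bu3SnH (slow addition), LiCl, THF, 50 °C
Reagents that add atoms: carbon monoxide [C-]#[O+]
Why: In this palladium-catalysed reductive carbonylation of an enol triflate, oxidative addition, CO insertion and hydride transfer from the stannane give the enal, while the merely homoallylic acetates cannot ionise.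

**Compound list**
1 | methyl 3-oxocyclopent-1-ene-1-carboxylate | COC(=O)C1=CC(=O)CC1 | starting material
2 | methyl (1R)-3-(diphenylsilyloxy)cyclopent-2-ene-1-carboxylate | C1=C(O[SiH](c2ccccc2)c2ccccc2)CC[C@H]1C(=O)OC | intermediate
3 | methyl (1R,2S)-3-oxo-2-(prop-2-en-1-yl)cyclopentane-1-carboxylate | O=C1CC[C@@H](C(=O)OC)[C@@H]1CC=C | intermediate
4 | methyl (1R)-3-(tert-butyldimethylsilyloxy)-2-(prop-2-en-1-yl)cyclopent-2-ene-1-carboxylate | C=CCC1=C(O[Si](C)(C)C(C)(C)C)CC[C@H]1C(=O)OC | intermediate
5 | methyl (1R,2S)-2-(tert-butyldimethylsilyloxy)-3-oxo-2-(prop-2-en-1-yl)cyclopentane-1-carboxylate | O=C1CC[C@@H](C(=O)OC)[C@@]1(O[Si](C)(C)C(C)(C)C)CC=C | intermediate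
6 | methyl (1R,2S)-2-(tert-butyldimethylsilyloxy)-3-oxo-2-(2-oxoethyl)cyclopentane-1-carboxylate | O=C1CC[C@@H](C(=O)OC)[C@@]1(O[Si](C)(C)C(C)(C)C)CC=O | intermediate
7 | methyl (1R,2S)-2-(tert-butyldimethylsilyloxy)-2-[(E)-2-(tert-butyldimethylsilyloxy)ethenyl]-3-oxocyclopentane-1-carboxylate | O=C1CC[C@@H](C(=O)OC)[C@@]1(O[Si](C)(C)C(C)(C)C)/C=C/O[Si](C)(C)C(C)(C)C | intermediate
8 | (3S)-3,7-dimethylocta-1,6-diene | C=C[C@@H](C)CCC=C(C)C | starting material
9 | 2-[(1E,3S)-3,7-dimethylocta-1,6-dien-1-yl]-4,4,5,5-tetramethyl-1,3,2-dioxaborolane | CC1(C)OB(/C=C/[C@@H](C)CCC=C(C)C)OC1(C)C | intermediate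
10 | (1E,3S)-1-iodo-3,7-dimethylocta-1,6-diene | I/C=C/[C@@H](C)CCC=C(C)C | intermediate
11 | [(1E,3S)-3,7-dimethylocta-1,6-dien-1-yl]lithium | [Li]/C=C/[C@@H](C)CCC=C(C)C | intermediate
12 | [(1E,3S)-3,7-dimethylocta-1,6-dien-1-yl]magnesium bromide | Br[Mg]/C=C/[C@@H](C)CCC=C(C)C | intermediate
13 | bromomagnesium cis-1,2-dialkenylcyclopentanolate (both alkenyl groups and the ester on one face) | Br[Mg]O[C@]1(/C=C/[C@@H](C)CCC=C(C)C)CC[C@@H](C(=O)OC)[C@@]1(O[Si](C)(C)C(C)(C)C)/C=C/O[Si](C)(C)C(C)(C)C | intermediate
14 | bromomagnesium Z,Z-cyclonona-1,5-dienolate (nine-membered ring enolate with the C6 ester) | Br[Mg]O/C1=C/[C@@H]([C@@H](C)CCC=C(C)C)[C@@H](O[Si](C)(C)C(C)(C)C)/C=C(/O[Si](C)(C)C(C)(C)C)[C@H](C(=O)OC)CC1 | intermediate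
15 | 3,5-bis(tert-butyldimethylsilyloxy)-2-[(2S)-6-methylhept-5-en-2-yl]bicyclo[4.3.1]dec-4-ene-9,10-dione | CC(C)(C)[Si](C)(C)OC1=C[C@H](O[Si](C)(C)C(C)(C)C)[C@H]([C@@H](C)CCC=C(C)C)[C@@H]2C(=O)CC[C@H]1C2=O | intermediate
16 | C9 enol triflate of 15 | CC(C)(C)[Si](C)(C)OC1=C[C@H](O[Si](C)(C)C(C)(C)C)[C@H]([C@@H](C)CCC=C(C)C)[C@@H]2C(OS(=O)(=O)C(F)(F)F)=CC[C@H]1C2=O | intermediate
17 | C10 alcohol (OH syn to the four-carbon bridge) | CC(C)(C)[Si](C)(C)OC1=C[C@H](O[Si](C)(C)C(C)(C)C)[C@H]([C@@H](C)CCC=C(C)C)[C@@H]2C(OS(=O)(=O)C(F)(F)F)=CC[C@H]1[C@@H]2O | intermediate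
18 | 3,10-dihydroxy-5-oxo enol triflate | O=C1C[C@H](O)[C@H]([C@@H](C)CCC=C(C)C)[C@@H]2C(OS(=O)(=O)C(F)(F)F)=CC[C@H]1[C@@H]2O | intermediate
19 | 3,10-dihydroxy-5-methylidene enol triflate | C=C1C[C@H](O)[C@H]([C@@H](C)CCC=C(C)C)[C@@H]2C(OS(=O)(=O)C(F)(F)F)=CC[C@H]1[C@@H]2O | intermediate
20 | 3,10-diacetoxy-5-methylidene enol triflate | C=C1C[C@H](OC(C)=O)[C@H]([C@@H](C)CCC=C(C)C)[C@@H]2C(OS(=O)(=O)C(F)(F)F)=CC[C@H]1[C@@H]2OC(C)=O | intermediate
21 | (1R,2R,3S,6R,10S)-3,10-diacetoxy-5-methylidene-2-[(2S)-6-methylhept-5-en-2-yl]bicyclo[4.3.1]dec-8-ene-9-carbaldehyde | C=C1C[C@H](OC(C)=O)[C@H]([C@@H](C)CCC=C(C)C)[C@@H]2C(C=O)=CC[C@H]1[C@@H]2OC(C)=O | target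

**Step count**
- Total steps: 14.
- Longest linear sequence: 12 (steps 1–5 and 8–14).

**Steps most likely to fail**

**1. Step 8.**
- The Grignard reagent may add from the wrong face. The resulting trans-dialkenyl carbinolate cannot reach the boat array.
- The silyl group may migrate from the C5 oxygen to the neighbouring alkoxide. This moves the charge to C5 and opens β-elimination of the C3 silyloxy group.
- The enolate may be protonated, or the acylation may be reversed by the released methoxide.
- Fallback: it sets out from 7 and 10 and returns at 15. It splits the cascade and replaces the ester electrophile with an aldehyde. The organocerium reagent from 11 and CeCl3 is added at −78 °C and quenched cold to give the tertiary carbinol F1, whose diastereomers can be separated at this stage. DIBAL-H at −78 °C reduces the ester to the hydroxy aldehyde F2. KH with 18-crown-6 then runs the oxy-Cope rearrangement with a transannular aldol closure, which has no leaving group that could reverse it, and gives the hydroxy ketone F3. Dess–Martin periodinane oxidises F3 to 15.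

**2. Step 5.**
- Geometric control in the enol silane formation may be poor. The ketone may also be silylated, or the β-silyloxy group may be lost.
- Fallback: it sets out from 6 and returns at 19. It makes the enol geometry irrelevant by a later redox correction. The mixture of 7 and its Z isomer F4 is carried through steps 8–12 and gives 19 together with its C3 epimer F5. The less hindered C3 alcohol of the mixture is oxidised with one equivalent of Dess–Martin periodinane to the C3 ketone F6, in which the C2 side chain sits in its equatorial, more stable position. LiBH(s-Bu)3 attacks from the exo face and converges on the axial C3 alcohol 19.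

**3. Step 12.**
- Olefination of the ketone next to the bridgehead may be slow. Retro-aldol cleavage of the doubly β-hydroxylated ketone may compete.
- Fallback: it sets out from 18 and returns at 19. It replaces the titanium–zinc carbenoid with an addition–elimination sequence (Peterson olefination). Both alcohols are capped with TESOTf and 2,6-lutidine to give the bis(triethylsilyl) ether F7. Me3SiCH2MgCl with CeCl3 at −78 °C adds to the ketone to give the β-hydroxysilane F8. HF·pyridine then causes the elimination and removes both silyl ethers to give 19.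

**Further compounds**
F1 | step 8 | tertiary cis-1,2-dialkenylcyclopentanol (protonated 13) | O[C@]1(/C=C/[C@@H](C)CCC=C(C)C)CC[C@@H](C(=O)OC)[C@@]1(O[Si](C)(C)C(C)(C)C)/C=C/O[Si](C)(C)C(C)(C)C
F2 | step 8 | hydroxy aldehyde from F1 | O[C@]1(/C=C/[C@@H](C)CCC=C(C)C)CC[C@@H](C=O)[C@@]1(O[Si](C)(C)C(C)(C)C)/C=C/O[Si](C)(C)C(C)(C)C
F3 | step 8 | 10-hydroxy-9-ketone from the oxy-Cope/transannular aldol sequence | CC(C)(C)[Si](C)(C)OC1=C[C@H](O[Si](C)(C)C(C)(C)C)[C@H]([C@@H](C)CCC=C(C)C)[C@@H]2C(=O)CC[C@H]1[C@@H]2O
F4 | step 5 | Z isomer of 7 | O=C1CC[C@@H](C(=O)OC)[C@@]1(O[Si](C)(C)C(C)(C)C)/C=C\O[Si](C)(C)C(C)(C)C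
F5 | step 5 | C3 epimer of 19 | C=C1C[C@@H](O)[C@H]([C@@H](C)CCC=C(C)C)[C@@H]2C(OS(=O)(=O)C(F)(F)F)=CC[C@H]1[C@@H]2O
F6 | step 5 | C3 ketone | C=C1CC(=O)[C@H]([C@@H](C)CCC=C(C)C)[C@@H]2C(OS(=O)(=O)C(F)(F)F)=CC[C@H]1[C@@H]2O
F7 | step 12 | bis(triethylsilyl) ether of 18 | O=C1C[C@H](O[Si](CC)(CC)CC)[C@H]([C@@H](C)CCC=C(C)C)[C@@H]2C(OS(=O)(=O)C(F)(F)F)=CC[C@H]1[C@@H]2O[Si](CC)(CC)CC
F8 | step 12 | β-hydroxysilane (configuration at C5 immaterial) | C[Si](C)(C)CC1(O)C[C@H](O[Si](CC)(CC)CC)[C@H]([C@@H](C)CCC=C(C)C)[C@@H]2C(OS(=O)(=O)C(F)(F)F)=CC[C@H]1[C@@H]2O[Si](CC)(CC)CC
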